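The readings are simulated on assumed constants.

If target were to lose the lead at 25 h in violet, teal or red, what would you have to find in the numbers?

| setting | north-west | south-east | north | violet | teal | red |
|---|---|---|---|---|---|---|
| acidic substrate | 0.52 M | 0.52 M | 0.52 M | 0.52 M | 0.52 M | 0.52 M |
| electrophile | 0.46 M | 0.64 M | 0.76 M | 0.660 M | 0.550 M | 0.790 M |
| gas | 200 mM (held) | 200 mM (held) | 200 mM (held) | 200 mM (held) | 200 mM (held) | 200 mM (held) |
| remark | run made earlier | run made earlier | run made earlier |  |  |  |
| time |  |  |  | 25 h | 25 h | 25 h |

| run | time / h | target / % | acidic substrate / % | side product / % | anion / % |
|---|---|---|---|---|---|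
| north-west | 2.50 | 2 | 89 | 3 | 7 |
| north-west | 5.00 | 12 | 69 | 2 | 16 |
| north-west | 8.00 | 21 | 52 | 5 | 19 |
| north-west | 10.0 | 29 | 45 | 7 | 21 |
| north-west | 12.0 | 34 | 35 | 7 | 23 |
| south-east | 2.50 | 4 | 87 | 2 | 10 |
| south-east | 5.00 | 13 | 75 | 2 | 13 |
| south-east | 8.00 | 28 | 53 | 4 | 17 |
| south-east | 10.0 | 34 | 43 | 6 | 17 |
| south-east | 12.0 | 40 | 35 | 9 | 18 |
| north | 1.00 | 3 | 96 | 0 | 5 |
| north | 2.00 | 7 | 88 | 0 | 8 |
| north | 4.00 | 9 | 77 | 1 | 11 |
| north | 6.00 | 19 | 66 | 3 | 13 |
| north | 12.0 | 45 | 36 | 6 | 16 |

(standard deviation of a reading: 1.5 percentage points)

- which of these there is most of at the end, counted by the acidic substrate in it, violet (acidic substrate / side product / anion / target)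
- which of these there is most of at the end, counted by the acidic substrate in it, teal (acidic substrate / side product / anion / target)
- which of these there is most of at the end, counted by the acidic substrate in it, red (acidic substrate / side product / anion / target)
- how much there is at the end of the one of these that leads, in percent of the acidic substrate charged: violet
- how much there is at the end of the one of these that leads, in percent of the acidic substrate charged: teal
- how much there is at the end of the one of these that leads, in percent of the acidic substrate charged: red

- percent here means acidic substrate units held: one side product counts as two
- what was read earlier has a scatter of 1.5 percentage points, one standard deviation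
- at the start none of the gas is in solution

Follow one unit of acidic substrate. It waits, as acidic substrate or as anion, and then I take it to leave for target or for side product. The south-east run is the nearest to violet in electrophile, and its last reading gives 81.6%. Call this the fork share, target over target plus side product; it is a selectivity, read with the scatter of the readings. The north-west and north runs read 82.9% and 88.2%.

Now turn the question round. For side product to beat target, the fork share has to fall under one in two, and you stand far above that. For the waiting forms together to beat target while the share holds, they must keep more of the charge than the share divided by one plus the share, which is 44.9%. The south-east run still had 53.0% waiting at 12.0 h, which is 8.1 percentage points above that line. But it had lost 17 points in the previous 4.00 h. At that pace I reckon its crossing about 1.90 h after that reading, and 13.0 h lie between that reading and the asked time. Reckoned the same way, with the line from its own last reading, the north-west run, below teal in electrophile, has a line of 45.3% and a crossing about 3.90 h after 12.0 h. The north run, nearest to red, has a line of 46.9% and a crossing about 1.14 h after 12.0 h. So my reckoning puts target in front in violet, teal and red.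

The forecast names target as well, with 65% in violet, 60% in teal and 72% in red: “Target leads in all three.”

The flask gives target in the lead at 76.3% in violet, 69.8% in teal and 81.8% in red, and the violet figure stands 11 points above the forecast.

    target → over-reaction product (k = 1.16 × 10⁻⁷ min⁻¹)
    acidic substrate + anion → side product (k = 0.00117 L mol⁻¹ min⁻¹)
    acidic substrate + free base ⇌ protonated base + anion, settled at all times (K = 6.70)
    electrophile + anion → target (k = 0.00899 L mol⁻¹ min⁻¹)
    gas ⇌ free base, rate k5*(csat - [free base]) (kL = 0.00248 min⁻¹)

In violet at 25.0 h the waiting forms hold 15.1%, less than the 44.9% line. The same violet flask read at 6.0 h stands on the other side of the line, with 79.0% waiting, and there acidic substrate leads with 65.5% against 17.9% of target.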